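**Strategy.** The cyclopentanone ring of the target (C1, C2, C3, C3a, C7a of the hexahydroindene) is treated as a ring-opened 7-norbornenone: the C2 carbonyl is the one-carbon bridge, C3a and C7a come from an E-enedione, and the C1 and C3 ethyl groups from the cleaved norbornene alkene. One enantioselective Diels–Alder reaction between the twofold-symmetric (E)-oct-4-ene-3,6-dione and 5,5-dimethoxycyclopentadiene forms the C1–C7a and C3–C3a bonds, closes the five-membered ring and fixes the trans C3a/C7a pair in absolute terms. Ethenolysis, then a lactone-enolate Claisen rearrangement, build the cyclohexene with its two quaternary carbons C4 and C5.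

Key step: step 5

Remarks on the chemistry (assumptions and design points):
- (a) The (S)-oxazaborolidinium catalyst is assumed to give 10 in the sense drawn; if the first run shows the opposite sense, the (R)-catalyst is used with nothing else changed.
- (b) Diene 9 is made separately and used as a cold solution, because the base that generates it is incompatible with enedione 5 and with the Lewis acid.
- (c) Ring opening of 10 leaves the two future α-ethyl groups cis to each other, so only the one next to the former endo acyl group must be inverted at the end.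
- (d) Locants in 12–18 and 24: the cyclopentane carbon that carried the endo acyl group of 10 is C1, the other acyl-bearing carbon is C2, the ketal carbon is C4. Relative configuration: 1,2-trans; 2,3-trans; 1,5-cis; 3,5-cis.

Step 1
Reactants: 1 fumaryl chloride
Product: 2 (E)-N1,N4-dimethoxy-N1,N4-dimethylbut-2-enediamide
Conditions: MeNH(OMe)·HCl (2.2 equiv), pyridine, CH2Cl2, 0 °C → rt
Reagents that add atoms: N,O-dimethylhydroxylamine hydrochloride, CNOC.Cl
Why: Twofold N-acylation of the amine by the acid chloride (amide formation) should proceed without touching the E alkene.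

Step 2
Reactants: 2 (E)-N1,N4-dimethoxy-N1,N4-dimethylbut-2-enediamide; 3 ethylmagnesium bromide
Product: 5 (E)-oct-4-ene-3,6-dione, via bis(bromomagnesium) tetrahedral adduct 4 (not isolated)
Conditions: EtMgBr (2.3 equiv), THF, −78 → −20 °C; poured into cold 1 M HCl
Reagents that add atoms: none
Why: Weinreb ketone synthesis, in which each amide takes one ethyl group and stays locked as the magnesium chelate 4 until the cold acidic quench, so that neither over-addition nor conjugate addition to the finished enedione should occur.

Step 3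
Reactants: 6 cyclopentanone
Product: 8 2,5-dibromo-1,1-dimethoxycyclopentane (diastereomer mixture), via 1,1-dimethoxycyclopentane 7 (not isolated)
Conditions: HC(OMe)3, MeOH, TsOH (cat.), rt; then Br2 (2.0 equiv), 0 °C → rt
Reagents that add atoms: trimethyl orthoformate, COC(OC)OC; bromine, BrBr
Why: Acid-catalysed ketalisation followed by α-bromination of the ketal through its enol ether, the second bromine entering at the other α-carbon because enol ether formation toward a brominated carbon is disfavoured.

Step 4
Reactants: 8 2,5-dibromo-1,1-dimethoxycyclopentane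
Product: 9 5,5-dimethoxycyclopenta-1,3-diene (cold solution, used at once)
Conditions: KOt-Bu (2.5 equiv), THF, −40 → 0 °C; cold pentane/water partition, dried, solvent exchanged to CH2Cl2 below 0 °C
Reagents that add atoms: none
Why: Double E2 dehydrobromination should give the diene, which is kept cold and dilute because it dimerises by Diels–Alder reaction on standing and is freed from base before it meets the Lewis acid.

Step 5
Reactants: 5 (E)-oct-4-ene-3,6-dione; 9 5,5-dimethoxycyclopenta-1,3-diene
Product: 10 (1R,4S,5R,6R)-5,6-dipropanoyl-7,7-dimethoxybicyclo[2.2.1]hept-2-ene (C5 acyl exo; C6 acyl endo)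
Conditions: (S)-1-(2-methylphenyl)-3,3-diphenyltetrahydro-1H,3H-pyrrolo[1,2-c][1,3,2]oxazaborole (20 mol %), HN(SO2CF3)2 (20 mol %), CH2Cl2, −78 °C; 9 (1.5 equiv) added slowly as a cold solution
Reagents that add atoms: none
Why: Catalytic enantioselective Diels–Alder reaction (closest known type: cationic oxazaborolidine-catalysed additions of cyclopentadienes to acyclic enones and fumarates), in which the boron Lewis acid binds one of the two homotopic carbonyl groups of 5, lowers its LUMO, and the diene adds in a concerted, asynchronous, suprafacial [4+2] process. The new cyclopentane ring (C1, C7, C4, C5, C6) is closed by cycloaddition, both bonds (C1–C6 and C4–C5) forming on one face of the diene, so it is a pericyclic closure and not a stepwise cyclisation. C5 and C6 are set trans by stereospecific transfer of the E geometry of 5, C1 and C4 follow from the suprafacial mode, and the absolute sense is set by the catalyst, whose aryl group shields one enantioface of the bound enone. Only enantioface selectivity is required: the diene is symmetric, so there is no regiochemistry; one acyl group must end endo and the other exo whichever way the addition goes; and both carbonyl groups of 5 present the same alkene face to the catalyst. The uncatalysed reaction should be slow at −78 °C, and the ketal carbon of 9 should resist ionisation by the Lewis acid because the cation would be an antiaromatic cyclopentadienyl system.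

Step 6
Reactants: 10 (1R,4S,5R,6R)-5,6-dipropanoyl-7,7-dimethoxybicyclo[2.2.1]hept-2-ene; 11 ethylene
Product: 12 1,1'-(3,5-diethenyl-4,4-dimethoxycyclopentane-1,2-diyl)di(propan-1-one) (1,2-trans; 2,3-trans; 1,5-cis)
Conditions: ethylene (1 atm), second-generation Grubbs catalyst (H2IMes)(PCy3)Cl2Ru=CHPh (3 mol %), CH2Cl2 (0.01 M), rt
Reagents that add atoms: none
Why: Ring-opening cross-metathesis with ethylene (ethenolysis) is driven by release of norbornene strain, excess ethylene and dilution suppress ring-opening polymerisation, and the two vinyl groups necessarily emerge cis.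

Step 7
Reactants: 12 1,1'-(3,5-diethenyl-4,4-dimethoxycyclopentane-1,2-diyl)di(propan-1-one)
Product: 13 1,1'-(3,5-diethyl-4,4-dimethoxycyclopentane-1,2-diyl)di(propan-1-one) (1,2-trans; 2,3-trans; 1,5-cis)
Conditions: H2 (1 atm), Pd/C (10 %), EtOAc, rt
Reagents that add atoms: none
Why: Heterogeneous catalytic hydrogenation of two monosubstituted alkenes should leave the ketones, the ketal and all stereocentres untouched.

Step 8
Reactants: 13 1,1'-(3,5-diethyl-4,4-dimethoxycyclopentane-1,2-diyl)di(propan-1-one)
Product: 14 1-[3,5-diethyl-4,4-dimethoxy-2-(1-methoxybut-1-en-2-yl)cyclopentyl]propan-1-one (E/Z mixture)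
Conditions: MeOCH2PPh3Cl (1.15 equiv), KN(SiMe3)2, THF, −78 → 0 °C
Reagents that add atoms: (methoxymethyl)triphenylphosphonium chloride, COC[P+](c1ccccc1)(c1ccccc1)c1ccccc1.[Cl-]
Why: Wittig methoxymethylenation with about one equivalent of ylide should take the C2 propanoyl group, whose ring neighbours both point to the opposite face, in preference to the C1 propanoyl group, which is screened by the cis ethyl group on C5; the regioisomer is expected to be separable and the enol ether geometry is of no consequence.

Step 9
Reactants: 14 1-[3,5-diethyl-4,4-dimethoxy-2-(1-methoxybut-1-en-2-yl)cyclopentyl]propan-1-one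
Product: 16 2-(2,4-diethyl-3,3-dimethoxy-5-propanoylcyclopentyl)butanal (epimer mixture at the aldehyde α-carbon), via α-acetoxymercurio aldehyde 15 (not isolated)
Conditions: Hg(OAc)2 (1.1 equiv), KOAc, THF/H2O (10:1), 0 °C; then aq KI
Reagents that add atoms: water, O
Why: Mercury-assisted hydrolysis of an enol ether (oxymercuration to 15, then iodide-induced protodemercuration) works near neutrality and should spare the dimethyl ketal, which ordinary aqueous acid would cleave before the enol ether; the new α-centre is erased later by enolisation.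

Step 10
Reactants: 16 2-(2,4-diethyl-3,3-dimethoxy-5-propanoylcyclopentyl)butanal
Product: 18 methyl 2-(2,4-diethyl-3,3-dimethoxy-5-propanoylcyclopentyl)butanoate (epimer mixture at the ester α-carbon), via methyl hemiacetal 17 (not isolated)
Conditions: (C5H5NH)2Cr2O7, MeOH (6 equiv), DMF, rt
Reagents that add atoms: methanol, CO
Why: Oxidative esterification, in which the dichromate oxidises the hemiacetal 17 formed with methanol, runs without water, so the ketal cannot hydrolyse and any exchange with methanol regenerates it.

Step 11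
Reactants: 19 (E)-cinnamaldehyde
Product: 20 (E)-but-1-en-3-yn-1-ylbenzene
Conditions: Me3SiCHN2, LiN(i-Pr)2, THF, −78 °C → rt
Reagents that add atoms: (trimethylsilyl)diazomethane, C[Si](C)(C)C=[N+]=[N-]
Why: Colvin-type one-carbon homologation of an aldehyde to a terminal alkyne (addition of the lithiated silyldiazomethane, loss of silanolate and N2, 1,2-hydride shift) under aprotic conditions should keep the E alkene and avoid conjugate additions.

Step 12
Reactants: 20 (E)-but-1-en-3-yn-1-ylbenzene; 3 ethylmagnesium bromide
Product: 22 [(1E,3E)-3-ethyl-4-iodobuta-1,3-dien-1-yl]benzene, via dienylcopper 21 (not isolated)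
Conditions: EtMgBr, CuBr·SMe2, Et2O/Me2S, −45 °C; 20, −25 → −15 °C; then I2, THF, −50 → 0 °C
Reagents that add atoms: iodine, II
Why: Syn-carbocupration of a terminal alkyne (ethyl to the internal carbon, copper to the terminus) followed by iodinolysis with retention should place iodine trans to the styryl group, which is the alkene geometry needed for the later chirality transfer.

Step 13
Reactants: 18 methyl 2-(2,4-diethyl-3,3-dimethoxy-5-propanoylcyclopentyl)butanoate; 22 [(1E,3E)-3-ethyl-4-iodobuta-1,3-dien-1-yl]benzene
Product: 25 trans-fused 1,4,5,7-tetraethyl-6,6-dimethoxy-1-[(1E,3E)-2-ethyl-4-phenylbuta-1,3-dien-1-yl]hexahydrocyclopenta[c]pyran-3(1H)-one (dienyl group cis to H-7a; C4 epimer mixture), via dienyllithium 23 (not isolated), via lithium alkoxide 24 (not isolated)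
Conditions: 22, t-BuLi (2.0 equiv), Et2O, −78 °C; then 18 pre-stirred with CeCl3, THF, −78 → 20 °C; pH 7 work-up, Et3N-deactivated silica
Reagents that add atoms: none
Why: Iodine–lithium exchange with retention of alkene geometry, cerium-assisted 1,2-addition to the only free ketone (which suppresses enolisation and spares the hindered ester) and intramolecular transesterification of alkoxide 24 should give the six-membered lactone, the carbinol centre being set by a Felkin–Anh approach anti to C5 of 18, the ring carbon whose cis ethyl group blocks the other side, which places the dienyl group cis to H-7a.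

Step 14
Reactants: 25 trans-fused 1,4,5,7-tetraethyl-6,6-dimethoxy-1-[(1E,3E)-2-ethyl-4-phenylbuta-1,3-dien-1-yl]hexahydrocyclopenta[c]pyran-3(1H)-one
Product: 28 (1R,3S,3aR,4R,5S,7aR)-1,3,4,5,7-pentaethyl-2,2-dimethoxy-5-[(E)-2-phenylethenyl]-2,3,3a,4,5,7a-hexahydro-1H-indene-4-carboxylic acid, via silyl ketene acetal 26 (not isolated), via trimethylsilyl ester 27 (not isolated)
Conditions: KN(SiMe3)2, Me3SiCl/Et3N, THF, −78 °C; then toluene, 100 °C; then 1 M NaOH, THF, 0 °C, acidified cold with NaH2PO4
Reagents that add atoms: none
Why: Ireland–Claisen rearrangement of a lactone enolate (ring-contracting [3,3] shift), whose tether forces a boat-like, twisted bicyclo[2.2.2] array, so the dienyl group bonds to the ketene acetal face on which it sits (C4 set with CO2H cis to H-3a), the E alkene with ethyl toward the tether and styryl outward sets C5 (styryl cis to CO2H), and the twist that the trans ring fusion demands is the one this C1 epimer of the lactone provides.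

Step 15
Reactants: 28 (1R,3S,3aR,4R,5S,7aR)-1,3,4,5,7-pentaethyl-2,2-dimethoxy-5-[(E)-2-phenylethenyl]-2,3,3a,4,5,7a-hexahydro-1H-indene-4-carboxylic acid
Product: 30 (1S,3S,3aR,4R,5S,7aR)-1,3,4,5,7-pentaethyl-2-oxo-5-[(E)-2-phenylethenyl]-2,3,3a,4,5,7a-hexahydro-1H-indene-4-carboxylic acid, via C1-epimeric keto acid 29 (not isolated)
Conditions: 1 M HCl, THF, rt; extractive work-up; then DBU (3 equiv), CH2Cl2, rt; dilute acid wash
Reagents that add atoms: water, O
Why: Acid-catalysed ketal hydrolysis followed by base-mediated epimerisation through the ketone enolate should move the C1 ethyl group trans to the C7a substituent (relief of the cis-1,2 interaction and of allylic strain with the C7 ethyl group) to give the all-trans cyclopentanone, while C3 is already trans and the ring-fusion carbons, being β to the ketone, cannot epimerise.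

**Compound list**

1 | fumaryl chloride | O=C(Cl)/C=C/C(=O)Cl | starting material
2 | (E)-N1,N4-dimethoxy-N1,N4-dimethylbut-2-enediamide | CON(C)C(=O)/C=C/C(=O)N(C)OC | intermediate
3 | ethylmagnesium bromide | CC[Mg]Br | starting material
4 | bis(bromomagnesium) tetrahedral adduct of 2 with two ethyl groups | CCC(O[Mg]Br)(N(C)OC)/C=C/C(O[Mg]Br)(N(C)OC)CC | intermediate
5 | (E)-oct-4-ene-3,6-dione | CCC(=O)/C=C/C(=O)CC | intermediate
6 | cyclopentanone | O=C1CCCC1 | starting material
7 | 1,1-dimethoxycyclopentane | COC1(OC)CCCC1 | intermediate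
8 | 2,5-dibromo-1,1-dimethoxycyclopentane (diastereomer mixture) | COC1(OC)C(Br)CCC1Br | intermediate
9 | 5,5-dimethoxycyclopenta-1,3-diene | COC1(OC)C=CC=C1 | intermediate
10 | (1R,4S,5R,6R)-5,6-dipropanoyl-7,7-dimethoxybicyclo[2.2.1]hept-2-ene (C5 acyl exo, C6 acyl endo) | CCC(=O)[C@@H]1[C@@H](C(=O)CC)[C@@H]2C=C[C@H]1C2(OC)OC | intermediate
11 | ethylene | C=C | starting material
12 | 1,1'-(3,5-diethenyl-4,4-dimethoxycyclopentane-1,2-diyl)di(propan-1-one), 1,2-trans, 2,3-trans, 1,5-cis | CCC(=O)[C@@H]1[C@@H](C(=O)CC)[C@H](C=C)C(OC)(OC)[C@@H]1C=C | intermediate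
13 | 1,1'-(3,5-diethyl-4,4-dimethoxycyclopentane-1,2-diyl)di(propan-1-one), same relative configuration | CCC(=O)[C@@H]1[C@@H](C(=O)CC)[C@H](CC)C(OC)(OC)[C@@H]1CC | intermediate
14 | 1-[3,5-diethyl-4,4-dimethoxy-2-(1-methoxybut-1-en-2-yl)cyclopentyl]propan-1-one (E/Z mixture) | CCC(=O)[C@@H]1[C@@H](C(CC)=COC)[C@H](CC)C(OC)(OC)[C@@H]1CC | intermediate
15 | α-acetoxymercurio aldehyde derived from 14 | CCC(=O)[C@@H]1[C@@H](C(CC)(C=O)[Hg]OC(C)=O)[C@H](CC)C(OC)(OC)[C@@H]1CC | intermediate
16 | 2-(2,4-diethyl-3,3-dimethoxy-5-propanoylcyclopentyl)butanal (α-epimer mixture) | CCC(=O)[C@@H]1[C@@H](C(CC)C=O)[C@H](CC)C(OC)(OC)[C@@H]1CC | intermediate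
17 | methyl hemiacetal of 16 | CCC(=O)[C@@H]1[C@@H](C(CC)C(O)OC)[C@H](CC)C(OC)(OC)[C@@H]1CC | intermediate
18 | methyl 2-(2,4-diethyl-3,3-dimethoxy-5-propanoylcyclopentyl)butanoate (α-epimer mixture) | CCC(=O)[C@@H]1[C@@H](C(CC)C(=O)OC)[C@H](CC)C(OC)(OC)[C@@H]1CC | intermediate
19 | (E)-cinnamaldehyde | O=C/C=C/c1ccccc1 | starting material
20 | (E)-but-1-en-3-yn-1-ylbenzene | C#C/C=C/c1ccccc1 | intermediate
21 | [(1E,3E)-2-ethyl-4-phenylbuta-1,3-dien-1-yl]copper | [Cu]/C=C(CC)/C=C/c1ccccc1 | intermediate
22 | [(1E,3E)-3-ethyl-4-iodobuta-1,3-dien-1-yl]benzene | I/C=C(CC)/C=C/c1ccccc1 | intermediate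
23 | [(1E,3E)-2-ethyl-4-phenylbuta-1,3-dien-1-yl]lithium | [Li]/C=C(CC)/C=C/c1ccccc1 | intermediate
24 | lithium alkoxide of the tertiary dienyl carbinol formed at the C1 ketone of 18 | [Li]O[C@](CC)(/C=C(CC)/C=C/c1ccccc1)[C@@H]1[C@@H](C(CC)C(=O)OC)[C@H](CC)C(OC)(OC)[C@@H]1CC | intermediate
25 | trans-fused 1,4,5,7-tetraethyl-6,6-dimethoxy-1-[(1E,3E)-2-ethyl-4-phenylbuta-1,3-dien-1-yl]hexahydrocyclopenta[c]pyran-3(1H)-one (dienyl cis to H-7a, C4 epimer mixture) | CC[C@]1(/C=C(CC)/C=C/c3ccccc3)OC(=O)C(CC)[C@H]2[C@H](CC)C(OC)(OC)[C@H](CC)[C@H]12 | intermediate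
26 | trimethylsilyl ketene acetal of lactone 25 | CC[C@]1(/C=C(CC)/C=C/c3ccccc3)OC(O[Si](C)(C)C)=C(CC)[C@H]2[C@H](CC)C(OC)(OC)[C@H](CC)[C@H]12 | intermediate
27 | trimethylsilyl ester of 28 | CCC1=C[C@@](/C=C/c2ccccc2)(CC)[C@](CC)(C(=O)O[Si](C)(C)C)[C@@H]2[C@@H]1[C@@H](CC)C(OC)(OC)[C@H]2CC | intermediate
28 | (1R,3S,3aR,4R,5S,7aR)-1,3,4,5,7-pentaethyl-2,2-dimethoxy-5-[(E)-2-phenylethenyl]-2,3,3a,4,5,7a-hexahydro-1H-indene-4-carboxylic acid | CCC1=C[C@@](/C=C/c2ccccc2)(CC)[C@](CC)(C(=O)O)[C@@H]2[C@@H]1[C@@H](CC)C(OC)(OC)[C@H]2CC | intermediate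
29 | (1R,3S,3aR,4R,5S,7aR)-1,3,4,5,7-pentaethyl-2-oxo-5-[(E)-2-phenylethenyl]-2,3,3a,4,5,7a-hexahydro-1H-indene-4-carboxylic acid (C1 epimer of the target) | CCC1=C[C@@](/C=C/c2ccccc2)(CC)[C@](CC)(C(=O)O)[C@@H]2[C@@H]1[C@@H](CC)C(=O)[C@H]2CC | intermediate
30 | (1S,3S,3aR,4R,5S,7aR)-1,3,4,5,7-pentaethyl-2-oxo-5-[(E)-2-phenylethenyl]-2,3,3a,4,5,7a-hexahydro-1H-indene-4-carboxylic acid (CNP0132298.1) | CCC1=C[C@@](/C=C/c2ccccc2)(CC)[C@](CC)(C(=O)O)[C@@H]2[C@@H]1[C@H](CC)C(=O)[C@H]2CC | target

**Totals.** 15 steps in all; longest linear sequence 11 steps (steps 1, 2, 5, 6, 7, 8, 9, 10, 13, 14, 15).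

**The three steps most likely to fail**

Step 14. The tethered [3,3] shift may stall because the trans ring fusion resists the boat-like array, or heterolysis of the tertiary dienylic C–O bond (elimination or 1,3-shift) may outrun it. The fallback closes the six-membered ring by a reaction that is indifferent to the ring fusion; it sets out from 18 and returns at 28. The C1 ketone of 18 is methylenated (Ph3P=CH2) to the methylidene ester F4, which is saponified (LiOH) to the methylidene acid F5. The acid is esterified (DCC, DMAP) with (2E,4E)-3-ethyl-5-phenylpenta-2,4-dien-1-ol F6, itself made from 22 by iodine–lithium exchange and trapping with paraformaldehyde. The resulting allyl ester F7 undergoes an open-chain Ireland–Claisen rearrangement (LiN(i-Pr)2, Me3SiCl, THF, −78 → 60 °C) to the vinyl acid F8, which already holds the C4–C5 bond and both quaternary carbons. Ring-closing metathesis of its vinyl group with the 1,1-disubstituted alkene (second-generation Grubbs catalyst (H2IMes)(PCy3)Cl2Ru=CHPh) then forms the C6=C7 bond and gives 28. The price is an open-chain chair transition state with less certain facial control, so diastereomers may have to be separated, and the 2Z isomer of the alcohol would be used if the ketene acetal geometry requires it.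

Step 13. Facial selectivity in the addition to the hindered ketone may be poor; the wrong epimer at the carbinol carbon cannot reach the rearrangement geometry. The fallback replaces kinetic facial control by thermodynamic recycling; it sets out from 18 and returns at 25. The addition is run as before, and the C1-epimeric lactone F3 is separated and re-equilibrated through reversible heterolysis of its tertiary, doubly allylic C–O bond (ion-pair return within the six-membered ring; catalytic Sc(OTf)3, MeCN, −20 °C). 25 is removed from the equilibrium mixture by chromatography and F3 is recycled.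

Step 5. Enantioselectivity may erode through the uncatalysed background cycloaddition of the very reactive enedione, or the diene may be lost by dimerisation before it is captured. The fallback moves the asymmetric cycloaddition to the dienophile class for which this catalyst type is best documented and installs the ketones afterwards; it sets out from 9 and returns at 10. Diene 9 is combined with diethyl fumarate under the same oxazaborolidinium catalysis to give the diethyl ester adduct F1. Both esters are converted into the bis-Weinreb amide adduct F2 (MeNH(OMe)·HCl, i-PrMgCl, THF, −20 → 0 °C), and EtMgBr then gives 10 by Weinreb ketone synthesis.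

**Further compounds**

F1 | step 5 | diethyl trans-7,7-dimethoxybicyclo[2.2.1]hept-5-ene-2,3-dicarboxylate (same absolute sense as 10) | CCOC(=O)[C@@H]1[C@@H](C(=O)OCC)[C@@H]2C=C[C@H]1C2(OC)OC
F2 | step 5 | trans-N2,N3,7,7-tetramethoxy-N2,N3-dimethylbicyclo[2.2.1]hept-5-ene-2,3-dicarboxamide | CON(C)C(=O)[C@@H]1[C@@H](C(=O)N(C)OC)[C@@H]2C=C[C@H]1C2(OC)OC
F3 | step 13 | C1 epimer of lactone 25 (dienyl trans to H-7a) | CC[C@@]1(/C=C(CC)/C=C/c3ccccc3)OC(=O)C(CC)[C@H]2[C@H](CC)C(OC)(OC)[C@H](CC)[C@H]12
F4 | step 14 | methyl 2-[5-(but-1-en-2-yl)-2,4-diethyl-3,3-dimethoxycyclopentyl]butanoate | C=C(CC)[C@@H]1[C@@H](C(CC)C(=O)OC)[C@H](CC)C(OC)(OC)[C@@H]1CC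
F5 | step 14 | 2-[5-(but-1-en-2-yl)-2,4-diethyl-3,3-dimethoxycyclopentyl]butanoic acid | C=C(CC)[C@@H]1[C@@H](C(CC)C(=O)O)[C@H](CC)C(OC)(OC)[C@@H]1CC
F6 | step 14 | (2E,4E)-3-ethyl-5-phenylpenta-2,4-dien-1-ol | OC/C=C(CC)/C=C/c1ccccc1
F7 | step 14 | (2E,4E)-3-ethyl-5-phenylpenta-2,4-dien-1-yl ester of F5 | C=C(CC)[C@@H]1[C@@H](C(CC)C(=O)OC/C=C(CC)/C=C/c2ccccc2)[C@H](CC)C(OC)(OC)[C@@H]1CC
F8 | step 14 | 2-[5-(but-1-en-2-yl)-2,4-diethyl-3,3-dimethoxycyclopentyl]-3-ethenyl-2,3-diethyl-5-phenylpent-4-enoic acid (quaternary centres as in 28) | C=C(CC)[C@@H]1[C@@H]([C@@](CC)(C(=O)O)[C@](CC)(C=C)/C=C/c2ccccc2)[C@H](CC)C(OC)(OC)[C@@H]1CC
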